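(The runs come from a simulation for substances that don't exist, noise included.)

Amounts first: epsilon, gamma and the flask keep the same ratios of coupling partner and free catalyst to substrate, so no pair of them varies the coupling partner by itself.

the same everywhere: free catalyst 10 mol%

|  | left-handed substrate | right-handed substrate | coupling partner | remark |
|---|---|---|---|---|
| epsilon | 0.10 M | 0.10 M | 1.5 equiv | run made earlier |
| gamma | 0.15 M | 0.15 M | 1.5 equiv | run made earlier |
| flask | 0.20 M | 0.20 M | 1.50 equiv |  |

| run | time / h | left-handed product / % | left-handed substrate / % |
|---|---|---|---|
| epsilon | 2.50 | 1.1 | 49.0 |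
| epsilon | 5.00 | 1.6 | 47.5 |
| epsilon | 8.00 | 3.4 | 47.1 |
| epsilon | 10.0 | 3.2 | 47.1 |
| epsilon | 12.0 | 3.8 | 46.5 |
| epsilon | 15.0 | 4.5 | 45.5 |
| gamma | 1.00 | 1.7 | 49.4 |
| gamma | 2.00 | 1.0 | 48.5 |
| gamma | 3.00 | 2.4 | 47.5 |
| gamma | 5.00 | 2.6 | 47.2 |
| gamma | 8.00 | 3.9 | 45.7 |
| gamma | 15.0 | 7.6 | 42.1 |

(standard deviation of a reading: 0.5 percentage points)

- free catalyst is single-handed; left-handed substrate and right-handed substrate are mirror images of each other, charged as a racemate, each of them at the stated concentration
- the analysis behind the earlier runs scatters by 0.5 percentage points, standard deviation

* apparent order in coupling partner when 20% of the left-handed substrate and right-handed substrate together are converted (percent change of the rate of making left-handed product for one percent more coupling partner charged)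

But the runs do give a pace. At 15.0 h, left-handed product reads 4.5% in epsilon and 7.6% in gamma, so percent made grows with concentration to a power m, read as 1.29, with the scatter of these readings in it. Scaling gamma's pace to the flask by m and counting left-handed product as the whole conversion, I get the target time T, the hours the flask needs to reach 20% at a steady pace: 27.2 h.

My first answer for the order is one, supposing that one coupling partner enters the step making product. So I go round again: in the flask, if each product formed takes one coupling partner, 0.0800 M of it has gone at 20% for a larger charge as for a smaller one, and the rate feels the charge less this amount. I therefore commit to an order above one. The forecast says 0.6, “loosely determined”, which is lower than mine.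

The flask gives 1.5.

    2 free catalyst → spent catalyst B (k = 0.0330 M⁻¹ min⁻¹)
    coupling partner + catalyst intermediate A → free catalyst + left-handed product (k = 0.130 M⁻¹ min⁻¹)
    coupling partner + catalyst intermediate B → free catalyst + right-handed product (k = 0.00280 M⁻¹ min⁻¹)
    free catalyst + left-handed substrate ⇌ catalyst intermediate A (K = 2.50 M⁻¹, k = 4.60 M⁻¹ min⁻¹)
    coupling partner + free catalyst → spent catalyst A (k = 0.0120 M⁻¹ min⁻¹)
    free catalyst + right-handed substrate ⇌ catalyst intermediate B (K = 23.0 M⁻¹, k = 5.80 M⁻¹ min⁻¹)

The flask reaches 20% at 40.8 h, later than T by a factor of 1.50, and already at 12.0 h spent catalyst A, a form outside the working round, holds 33.8% of the catalyst. A second flask with twice the free catalyst has a steady-pace target of 13.6 h, yet its rate comes out 6.66 times as large, more than the factor of 2 that a steady pace gives.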